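**Retrosynthetic overview**

1. Labels: the ten-membered ring is C1 (CH–O-methacryloyl), C2 (CH2), C3 (C(Me)OAc), C4 (C=O), C5, C6 (CH2), C7 (CMe)=C8 (Z), C9 (CH–O of the lactone), C10; the butenolide ring is O–C9–C10=C11(C13H2OAc)–C12(=O).
2. Last disconnections: the methacrylate at C1–O, then the C1–C10 bond. The ten-membered ring is closed last by an intramolecular Nozaki–Hiyama–Kishi addition of a C10–Br bromobutenolide to a C1 aldehyde, which also creates the C1 carbinol stereocentre from an acyclic chain that carries only C3 and C9.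
3. Enabling feature: C10 is both a ring atom of the ten-membered carbocycle and the β-carbon of the butenolide ring, and its ring neighbour C1 is a carbinol. A C10–Br bond is therefore a vinylogous acyl bromide that is easily metalated, and C1–C10 is the one ring bond that an alkenylmetal–aldehyde addition can form.
4. Butenolide (first ring): Vilsmeier–Haack bromoformylation of a tetronic acid installs C10–Br and the C13 carbon together; the tetronic acid comes from Zn–ProPhenol alkynylation of a Z-enal with methyl propiolate (sets C9), then oxa-Michael addition–lactonization.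
5. Chain: C5–C6 by alkylation of a methyl ketone that can enolize only away from quaternary C3 (C3 from (R)-citramalic acid) with a Z-allylic bromide from carbomagnesiation–iodination of propargyl alcohol (fixes C7=C8). Ring order: butenolide, then ten-membered ring.

Key step: step 18

Assumption: (S,S)-ProPhenol is taken as the ligand enantiomer that delivers the 4R carbinol in step 9; if the sense is opposite, (R,R)-ProPhenol is used in the same way.

**Route**

Step 1
Reactants: 1 propargyl alcohol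
Product: 3 (Z)-3-iodo-2-methylprop-2-en-1-ol, via alkenylmagnesium alkoxide 2 (not isolated)
Conditions: MeMgBr (2.5 equiv), CuI (10 mol %), THF, −10 °C to rt; then I2, −10 °C; H2O
Reagents that add atoms: methylmagnesium bromide, C[Mg]Br; iodine, I-I
Why: Copper-catalysed anti-carbomagnesiation of the propargylic alkoxide places methyl on the proximal alkyne carbon and magnesium on the terminal carbon cis to CH2O in a five-membered chelate, and iodinolysis with retention should give the Z-iodoalkene whose cis CH2/iodine arrangement later becomes the Z C7=C8 ring bond.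

Step 2
Reactants: 3 (Z)-3-iodo-2-methylprop-2-en-1-ol
Product: 4 (Z)-3-bromo-1-iodo-2-methylprop-1-ene
Conditions: CBr4, PPh3, CH2Cl2, 0 °C
Reagents that add atoms: carbon tetrabromide, BrC(Br)(Br)Br
Why: Appel bromination converts the primary allylic alcohol into the bromide by SN2 displacement under neutral conditions, without touching the alkenyl iodide or the double-bond geometry.

Step 3
Reactants: 5 (R)-citramalic acid
Product: 6 (R)-2-(2,2,4-trimethyl-5-oxo-1,3-dioxolan-4-yl)acetic acid
Conditions: 2,2-dimethoxypropane, TsOH·H2O (cat.), CH2Cl2, rt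
Reagents that add atoms: 2,2-dimethoxypropane, COC(C)(C)OC
Why: Acid-catalysed transacetalization closes the five-membered dioxolanone on the α-hydroxy acid only, which differentiates the carboxyl that becomes C4 from the one that becomes C1 and leaves the chiral-pool C3 centre untouched.

Step 4
Reactants: 6 (R)-2-(2,2,4-trimethyl-5-oxo-1,3-dioxolan-4-yl)acetic acid
Product: 8 (R)-3-hydroxy-3-methyldihydrofuran-2(3H)-one, via hydroxyethyl dioxolanone 7 (not isolated)
Conditions: BH3·SMe2, THF, 0 °C to rt; MeOH; then TsOH·H2O (cat.), CH2Cl2, rt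
Reagents that add atoms: none
Why: Borane reduces the free carboxylic acid chemoselectively beside the dioxolanone, and acid-catalysed translactonization of the new primary alcohol onto the dioxolanone carbonyl expels acetone to give the γ-lactone (carboxylic acid reduction, then lactonization), the quaternary C3 centre not being involved.

Step 5
Reactants: 8 (R)-3-hydroxy-3-methyldihydrofuran-2(3H)-one
Product: 9 (R)-3,5-dihydroxy-3-methylpentan-2-one (open form of its cyclic hemiketal)
Conditions: MeLi (2.2 equiv), THF, −78 °C; H2O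
Reagents that add atoms: methyllithium, [Li]C
Why: After deprotonation of the tertiary alcohol, methyllithium adds once to the lactone carbonyl (organolithium mono-addition to a γ-lactone) because the tetrahedral lithium hemiketal alkoxide is stable at −78 °C and collapses only on work-up, giving the methyl ketone (C4=O, C5 methyl).

Step 6
Reactants: 9 (R)-3,5-dihydroxy-3-methylpentan-2-one
Product: 10 (R)-5-[(tert-butyldiphenylsilyl)oxy]-3-hydroxy-3-methylpentan-2-one
Conditions: TBDPSCl, imidazole, CH2Cl2, 0 °C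
Reagents that add atoms: tert-butyl(chloro)diphenylsilane, CC(C)(C)[Si](Cl)(c1ccccc1)c1ccccc1
Why: Silyl ether formation with a bulky silyl chloride is selective for the primary hydroxyl over the hindered tertiary α-ketol hydroxyl and draws the hemiketal equilibrium to the open ketone.

Step 7
Reactants: 10 (R)-5-[(tert-butyldiphenylsilyl)oxy]-3-hydroxy-3-methylpentan-2-one; 4 (Z)-3-bromo-1-iodo-2-methylprop-1-ene
Product: 11 (3R,7Z)-1-[(tert-butyldiphenylsilyl)oxy]-3-hydroxy-8-iodo-3,7-dimethyloct-7-en-4-one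
Conditions: LDA (2.2 equiv), THF, −78 °C; then 4, DMPU, −78 to −30 °C; H2O
Reagents that add atoms: none
Why: Because C3 is quaternary, the ketone can enolize only toward the methyl group, so the alkoxide–enolate dianion forms regiospecifically at C5 and its SN2 alkylation (enolate alkylation) with the primary allylic bromide forms the C5–C6 bond, while the alkenyl iodide and the non-enolizable C3 centre are unaffected.

Step 8
Reactants: 11 (3R,7Z)-1-[(tert-butyldiphenylsilyl)oxy]-3-hydroxy-8-iodo-3,7-dimethyloct-7-en-4-one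
Product: 12 (2Z,7R)-9-[(tert-butyldiphenylsilyl)oxy]-7-hydroxy-3,7-dimethyl-6-oxonon-2-enal
Conditions: CO (3 atm), Pd(PPh3)4 (5 mol %), Bu3SnH (slow addition), THF, 50 °C
Reagents that add atoms: carbon monoxide, [C-]#[O+]
Why: Palladium-catalysed reductive carbonylation (formylation) of the alkenyl iodide proceeds by oxidative addition, CO insertion and hydride transfer from tin with retention of the double-bond geometry, and the ketone, tertiary alcohol and silyl ether are inert to it.

Step 9
Reactants: 12 (2Z,7R)-9-[(tert-butyldiphenylsilyl)oxy]-7-hydroxy-3,7-dimethyl-6-oxonon-2-enal; 13 methyl propiolate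
Product: 14 methyl (4R,5Z,10R)-12-[(tert-butyldiphenylsilyl)oxy]-4,10-dihydroxy-6,10-dimethyl-9-oxododec-5-en-2-ynoate
Conditions: Me2Zn (4 equiv), (S,S)-ProPhenol (20 mol %), Ph3P=O (40 mol %), toluene, 0 °C; H2O
Reagents that add atoms: none
Why: Zn–ProPhenol-catalysed enantioselective alkynylation adds the zinc acetylide of methyl propiolate to the enal aldehyde in preference to the hindered ketone, and the C9 carbinol configuration (4R in 14) is set by the chiral dinuclear zinc catalyst, the remote C3 centre exerting no influence.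

Step 10
Reactants: 14 methyl (4R,5Z,10R)-12-[(tert-butyldiphenylsilyl)oxy]-4,10-dihydroxy-6,10-dimethyl-9-oxododec-5-en-2-ynoate
Product: 16 (5R)-4-(allyloxy)-5-[(1Z,6R)-8-[(tert-butyldiphenylsilyl)oxy]-6-hydroxy-2,6-dimethyl-5-oxooct-1-en-1-yl]furan-2(5H)-one, via allyloxy enoate 15 (not isolated)
Conditions: allyl alcohol/THF, NaH (0.2 equiv), 0 °C to rt
Reagents that add atoms: allyl alcohol, C=CCO
Why: Oxa-Michael addition of allyloxide to the ynoate gives a push–pull β-allyloxy enoate whose geometry equilibrates, and lactonization of the C9 hydroxyl onto the ester (conjugate addition–lactonization route to tetronates) closes the butenolide ring without breaking the C9–O bond, so the C9 configuration is retained.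

Step 11
Reactants: 16 (5R)-4-(allyloxy)-5-[(1Z,6R)-8-[(tert-butyldiphenylsilyl)oxy]-6-hydroxy-2,6-dimethyl-5-oxooct-1-en-1-yl]furan-2(5H)-one
Product: 17 (3R,7Z)-8-[(2R)-3-(allyloxy)-5-oxo-2,5-dihydrofuran-2-yl]-1-[(tert-butyldiphenylsilyl)oxy]-3,7-dimethyl-4-oxooct-7-en-3-yl acetate
Conditions: Ac2O, DMAP, Et3N, CH2Cl2, rt to 35 °C
Reagents that add atoms: acetic anhydride, CC(=O)OC(C)=O
Why: DMAP-catalysed acylation esterifies the only free hydroxyl, the hindered tertiary α-ketol OH at C3, with retention; it is placed here because the tertiary acetate would not survive the alkoxide of step 10 and a free tertiary alcohol would react in step 13.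

Step 12
Reactants: 17 (3R,7Z)-8-[(2R)-3-(allyloxy)-5-oxo-2,5-dihydrofuran-2-yl]-1-[(tert-butyldiphenylsilyl)oxy]-3,7-dimethyl-4-oxooct-7-en-3-yl acetate
Product: 18 (3R,7Z)-1-[(tert-butyldiphenylsilyl)oxy]-8-[(2R)-3-hydroxy-5-oxo-2,5-dihydrofuran-2-yl]-3,7-dimethyl-4-oxooct-7-en-3-yl acetate
Conditions: Pd(PPh3)4 (3 mol %), morpholine, THF, 0 °C; cold dilute aqueous acid wash
Reagents that add atoms: none
Why: Tsuji–Trost deallylation: zerovalent palladium ionizes the allyl enol ether, whose leaving group is the stabilized tetronate anion, and morpholine captures the allyl unit, while the hindered trisubstituted allylic C9–O lactone bond is expected to ionize much more slowly at 0 °C.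

Step 13
Reactants: 18 (3R,7Z)-1-[(tert-butyldiphenylsilyl)oxy]-8-[(2R)-3-hydroxy-5-oxo-2,5-dihydrofuran-2-yl]-3,7-dimethyl-4-oxooct-7-en-3-yl acetate
Product: 20 (3R,7Z)-8-[(2R)-3-bromo-4-formyl-5-oxo-2,5-dihydrofuran-2-yl]-1-[(tert-butyldiphenylsilyl)oxy]-3,7-dimethyl-4-oxooct-7-en-3-yl acetate, via iminium bromide 19 (not isolated)
Conditions: (bromomethylene)dimethyliminium bromide (2.5 equiv), CH2Cl2, 0 °C to rt; then H2O, 0 °C
Reagents that add atoms: (bromomethylene)dimethyliminium bromide, C[N+](C)=CBr.[Br-]; water, O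
Why: Vilsmeier–Haack haloformylation of a cyclic β-dicarbonyl enol (as with 4-hydroxycoumarins) formylates the nucleophilic α-carbon C11 and converts the C10 enol into the vinylogous acyl bromide, and hydrolysis of the iminium salt unveils the aldehyde, so the C13 carbon and the C10–Br handle are installed together.

Step 14
Reactants: 20 (3R,7Z)-8-[(2R)-3-bromo-4-formyl-5-oxo-2,5-dihydrofuran-2-yl]-1-[(tert-butyldiphenylsilyl)oxy]-3,7-dimethyl-4-oxooct-7-en-3-yl acetate
Product: 21 (3R,7Z)-8-[(2R)-3-bromo-4-(hydroxymethyl)-5-oxo-2,5-dihydrofuran-2-yl]-1-[(tert-butyldiphenylsilyl)oxy]-3,7-dimethyl-4-oxooct-7-en-3-yl acetate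
Conditions: NaBH4 (0.3 equiv), CeCl3·7H2O, MeOH/CH2Cl2, −78 °C
Reagents that add atoms: none
Why: Luche 1,2-reduction at −78 °C reduces the highly electrophilic aldehyde selectively over the hindered C4 ketone and the lactone, the cerium salt suppressing conjugate addition–elimination at the C10–Br position.

Step 15
Reactants: 21 (3R,7Z)-8-[(2R)-3-bromo-4-(hydroxymethyl)-5-oxo-2,5-dihydrofuran-2-yl]-1-[(tert-butyldiphenylsilyl)oxy]-3,7-dimethyl-4-oxooct-7-en-3-yl acetate
Product: 22 (3R,7Z)-8-[(2R)-4-(acetoxymethyl)-3-bromo-5-oxo-2,5-dihydrofuran-2-yl]-1-[(tert-butyldiphenylsilyl)oxy]-3,7-dimethyl-4-oxooct-7-en-3-yl acetate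
Conditions: Ac2O, pyridine, DMAP (cat.), CH2Cl2, 0 °C
Reagents that add atoms: acetic anhydride, CC(=O)OC(C)=O
Why: Standard pyridine/DMAP acylation of the primary allylic alcohol installs the C13 acetate of the target.

Step 16
Reactants: 22 (3R,7Z)-8-[(2R)-4-(acetoxymethyl)-3-bromo-5-oxo-2,5-dihydrofuran-2-yl]-1-[(tert-butyldiphenylsilyl)oxy]-3,7-dimethyl-4-oxooct-7-en-3-yl acetate
Product: 23 (3R,7Z)-8-[(2R)-4-(acetoxymethyl)-3-bromo-5-oxo-2,5-dihydrofuran-2-yl]-1-hydroxy-3,7-dimethyl-4-oxooct-7-en-3-yl acetate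
Conditions: HF·pyridine, pyridine, THF, 0 °C to rt
Reagents that add atoms: none
Why: Fluoride-mediated desilylation with buffered HF·pyridine is compatible with the acetates, the bromobutenolide and the base-sensitive C9–H.

Step 17
Reactants: 23 (3R,7Z)-8-[(2R)-4-(acetoxymethyl)-3-bromo-5-oxo-2,5-dihydrofuran-2-yl]-1-hydroxy-3,7-dimethyl-4-oxooct-7-en-3-yl acetate
Product: 24 (3R,7Z)-8-[(2R)-4-(acetoxymethyl)-3-bromo-5-oxo-2,5-dihydrofuran-2-yl]-3,7-dimethyl-1,4-dioxooct-7-en-3-yl acetate
Conditions: Dess–Martin periodinane, NaHCO3, CH2Cl2, 0 °C to rt; used without storage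
Reagents that add atoms: none
Why: Dess–Martin oxidation converts the primary alcohol into the aldehyde under buffered, amine-free conditions, so the β-acetoxy aldehyde is not exposed to base-induced elimination.

Step 18
Reactants: 24 (3R,7Z)-8-[(2R)-4-(acetoxymethyl)-3-bromo-5-oxo-2,5-dihydrofuran-2-yl]-3,7-dimethyl-1,4-dioxooct-7-en-3-yl acetate
Product: 25 [(4S,6R,10Z,11aR)-6-acetoxy-4-hydroxy-6,10-dimethyl-2,7-dioxo-2,4,5,6,7,8,9,11a-octahydrocyclodeca[b]furan-3-yl]methyl acetate
Conditions: CrCl2 (10 equiv), NiCl2 (2 mol % relative to CrCl2), DMSO/THF 3:1, rt, syringe-pump addition of 24 to a final 0.002 M; H2O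
Reagents that add atoms: none
Why: Zerovalent nickel (formed from NiCl2 by CrCl2) inserts into the C10–Br bond, a vinylogous acyl bromide and the only reactive carbon–halogen bond, transmetalation gives a trivalent alkenylchromium, and this adds to the C1 aldehyde to leave a chromium alkoxide that is hydrolysed on work-up. The closest known reaction type is the Nozaki–Hiyama–Kishi macrocyclization of alkenyl halides, including β-halo enoates, with aldehydes, which is used for eight- to twelve-membered carbocycles. The ten-membered ring is closed by intramolecular 1,2-addition of the C10 alkenylmetal to the C1 carbonyl (C1–C10 bond), with the Z C7=C8 bond and the planar butenolide acting as turn elements and high dilution suppressing intermolecular coupling. The new C1 stereocentre is controlled by the C9 centre through the butenolide plane: the tether should approach on the face on which C8 lies, and the chromium-bound aldehyde oxygen is expected to turn toward the C13 acetoxymethyl group, which can chelate chromium, so that H-1 and H-9 end up on the same face (1S, that is 4S in 25). The step needs chemoselectivity for the aldehyde over the C4 ketone, the lactone and the acetates, which the oxophilic but weakly basic alkenylchromium secures (ketones and esters are inert, and the hindered C4 ketone could only give a seven-membered ring). It also needs the acidic C9–H and the β-acetoxy aldehyde to survive, which the neutral conditions allow.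

Step 19
Reactants: 25 [(4S,6R,10Z,11aR)-6-acetoxy-4-hydroxy-6,10-dimethyl-2,7-dioxo-2,4,5,6,7,8,9,11a-octahydrocyclodeca[b]furan-3-yl]methyl acetate
Product: 26 CNP0115165.2, (4S,6R,10Z,11aR)-6-acetoxy-3-(acetoxymethyl)-6,10-dimethyl-2,7-dioxo-2,4,5,6,7,8,9,11a-octahydrocyclodeca[b]furan-4-yl 2-methylprop-2-enoate
Conditions: methacrylic anhydride, DMAP (cat.), i-Pr2NEt, CH2Cl2, 0 °C
Reagents that add atoms: methacrylic anhydride, C=C(C)C(=O)OC(=O)C(C)=C
Why: DMAP-catalysed acylation of the single free hydroxyl with methacrylic anhydride proceeds with retention at C1, and the low temperature and hindered amine base limit epimerization at C9 and translactonization onto the C1 oxygen.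

**Compound list**

1 | propargyl alcohol | C#CCO | starting material
2 | bromomagnesium (Z)-3-(bromomagnesio)-2-methylprop-2-en-1-olate (not isolated) | Br[Mg]OC/C(C)=C\[Mg]Br | intermediate
3 | (Z)-3-iodo-2-methylprop-2-en-1-ol | OC/C(C)=C\I | intermediate
4 | (Z)-3-bromo-1-iodo-2-methylprop-1-ene | BrC/C(C)=C\I | intermediate
5 | (R)-citramalic acid, (2R)-2-hydroxy-2-methylbutanedioic acid | C[C@@](O)(CC(=O)O)C(=O)O | starting material
6 | (R)-2-(2,2,4-trimethyl-5-oxo-1,3-dioxolan-4-yl)acetic acid | C[C@]1(CC(=O)O)OC(C)(C)OC1=O | intermediate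
7 | (R)-5-(2-hydroxyethyl)-2,2,5-trimethyl-1,3-dioxolan-4-one (not isolated) | C[C@]1(CCO)OC(C)(C)OC1=O | intermediate
8 | (R)-3-hydroxy-3-methyldihydrofuran-2(3H)-one | C[C@@]1(O)CCOC1=O | intermediate
9 | (R)-3,5-dihydroxy-3-methylpentan-2-one | C[C@@](O)(CCO)C(C)=O | intermediate
10 | (R)-5-[(tert-butyldiphenylsilyl)oxy]-3-hydroxy-3-methylpentan-2-one | C[C@@](O)(CCO[Si](c1ccccc1)(c1ccccc1)C(C)(C)C)C(C)=O | intermediate
11 | (3R,7Z)-1-[(tert-butyldiphenylsilyl)oxy]-3-hydroxy-8-iodo-3,7-dimethyloct-7-en-4-one | C[C@@](O)(CCO[Si](c1ccccc1)(c1ccccc1)C(C)(C)C)C(=O)CC/C(C)=C\I | intermediate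
12 | (2Z,7R)-9-[(tert-butyldiphenylsilyl)oxy]-7-hydroxy-3,7-dimethyl-6-oxonon-2-enal | C[C@@](O)(CCO[Si](c1ccccc1)(c1ccccc1)C(C)(C)C)C(=O)CC/C(C)=C\C=O | intermediate
13 | methyl propiolate | C#CC(=O)OC | starting material
14 | methyl (4R,5Z,10R)-12-[(tert-butyldiphenylsilyl)oxy]-4,10-dihydroxy-6,10-dimethyl-9-oxododec-5-en-2-ynoate | C[C@@](O)(CCO[Si](c1ccccc1)(c1ccccc1)C(C)(C)C)C(=O)CC/C(C)=C\[C@@H](O)C#CC(=O)OC | intermediate
15 | methyl (2E,4R,5Z,10R)-3-(allyloxy)-12-[(tert-butyldiphenylsilyl)oxy]-4,10-dihydroxy-6,10-dimethyl-9-oxododeca-2,5-dienoate (not isolated) | C[C@@](O)(CCO[Si](c1ccccc1)(c1ccccc1)C(C)(C)C)C(=O)CC/C(C)=C\[C@@H](O)/C(OCC=C)=C\C(=O)OC | intermediate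
16 | (5R)-4-(allyloxy)-5-[(1Z,6R)-8-[(tert-butyldiphenylsilyl)oxy]-6-hydroxy-2,6-dimethyl-5-oxooct-1-en-1-yl]furan-2(5H)-one | C[C@@](O)(CCO[Si](c1ccccc1)(c1ccccc1)C(C)(C)C)C(=O)CC/C(C)=C\[C@H]1OC(=O)C=C1OCC=C | intermediate
17 | (3R,7Z)-8-[(2R)-3-(allyloxy)-5-oxo-2,5-dihydrofuran-2-yl]-1-[(tert-butyldiphenylsilyl)oxy]-3,7-dimethyl-4-oxooct-7-en-3-yl acetate | C[C@@](OC(C)=O)(CCO[Si](c1ccccc1)(c1ccccc1)C(C)(C)C)C(=O)CC/C(C)=C\[C@H]1OC(=O)C=C1OCC=C | intermediate
18 | (3R,7Z)-1-[(tert-butyldiphenylsilyl)oxy]-8-[(2R)-3-hydroxy-5-oxo-2,5-dihydrofuran-2-yl]-3,7-dimethyl-4-oxooct-7-en-3-yl acetate | C[C@@](OC(C)=O)(CCO[Si](c1ccccc1)(c1ccccc1)C(C)(C)C)C(=O)CC/C(C)=C\[C@H]1OC(=O)C=C1O | intermediate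
19 | N-{[(5R)-5-[(1Z,6R)-6-acetoxy-8-[(tert-butyldiphenylsilyl)oxy]-2,6-dimethyl-5-oxooct-1-en-1-yl]-4-bromo-2-oxo-2,5-dihydrofuran-3-yl]methylidene}-N-methylmethanaminium bromide (not isolated) | C[C@@](OC(C)=O)(CCO[Si](c1ccccc1)(c1ccccc1)C(C)(C)C)C(=O)CC/C(C)=C\[C@H]1OC(=O)C(C=[N+](C)C)=C1Br.[Br-] | intermediate
20 | (3R,7Z)-8-[(2R)-3-bromo-4-formyl-5-oxo-2,5-dihydrofuran-2-yl]-1-[(tert-butyldiphenylsilyl)oxy]-3,7-dimethyl-4-oxooct-7-en-3-yl acetate | C[C@@](OC(C)=O)(CCO[Si](c1ccccc1)(c1ccccc1)C(C)(C)C)C(=O)CC/C(C)=C\[C@H]1OC(=O)C(C=O)=C1Br | intermediate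
21 | (3R,7Z)-8-[(2R)-3-bromo-4-(hydroxymethyl)-5-oxo-2,5-dihydrofuran-2-yl]-1-[(tert-butyldiphenylsilyl)oxy]-3,7-dimethyl-4-oxooct-7-en-3-yl acetate | C[C@@](OC(C)=O)(CCO[Si](c1ccccc1)(c1ccccc1)C(C)(C)C)C(=O)CC/C(C)=C\[C@H]1OC(=O)C(CO)=C1Br | intermediate
22 | (3R,7Z)-8-[(2R)-4-(acetoxymethyl)-3-bromo-5-oxo-2,5-dihydrofuran-2-yl]-1-[(tert-butyldiphenylsilyl)oxy]-3,7-dimethyl-4-oxooct-7-en-3-yl acetate | C[C@@](OC(C)=O)(CCO[Si](c1ccccc1)(c1ccccc1)C(C)(C)C)C(=O)CC/C(C)=C\[C@H]1OC(=O)C(COC(C)=O)=C1Br | intermediate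
23 | (3R,7Z)-8-[(2R)-4-(acetoxymethyl)-3-bromo-5-oxo-2,5-dihydrofuran-2-yl]-1-hydroxy-3,7-dimethyl-4-oxooct-7-en-3-yl acetate | C[C@@](OC(C)=O)(CCO)C(=O)CC/C(C)=C\[C@H]1OC(=O)C(COC(C)=O)=C1Br | intermediate
24 | (3R,7Z)-8-[(2R)-4-(acetoxymethyl)-3-bromo-5-oxo-2,5-dihydrofuran-2-yl]-3,7-dimethyl-1,4-dioxooct-7-en-3-yl acetate | C[C@@](OC(C)=O)(CC=O)C(=O)CC/C(C)=C\[C@H]1OC(=O)C(COC(C)=O)=C1Br | intermediate
25 | [(4S,6R,10Z,11aR)-6-acetoxy-4-hydroxy-6,10-dimethyl-2,7-dioxo-2,4,5,6,7,8,9,11a-octahydrocyclodeca[b]furan-3-yl]methyl acetate | O[C@H]1C[C@@](C)(OC(C)=O)C(=O)CC/C(C)=C\[C@H]2OC(=O)C(COC(C)=O)=C12 | intermediate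
26 | CNP0115165.2, (4S,6R,10Z,11aR)-6-acetoxy-3-(acetoxymethyl)-6,10-dimethyl-2,7-dioxo-2,4,5,6,7,8,9,11a-octahydrocyclodeca[b]furan-4-yl 2-methylprop-2-enoate | C=C(C)C(=O)O[C@H]1C[C@@](C)(OC(C)=O)C(=O)CC/C(C)=C\[C@H]2OC(=O)C(COC(C)=O)=C12 | target

**Summary**

Total step count: 19.
Longest linear sequence: 17 steps (steps 3 to 19, from (R)-citramalic acid 5); the allylic bromide 4 (steps 1 and 2) joins in step 7.

Three steps most likely to fail:

1. Step 18 (ring closure). The alkenylchromium may add to the wrong face of the C1 aldehyde, since the facial preference rests on a conformational and chelation argument only, and intermolecular coupling may compete with the ten-membered ring closure. Fallback: setting out from 24, the same CrCl2/NiCl2 closure is run and, if attack occurs mainly on the other face, the C1-epimeric macrocyclic alcohol F1 is taken on. Mitsunobu esterification of F1 with methacrylic acid (PPh3, DIAD, toluene, 0 °C) installs the methacrylate with inversion at C1 and comes back to the route at 26.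

2. Step 13 (bromoformylation). The hydrogen bromide released may ionize the allylic C9–O lactone bond, with loss of configuration or double-bond geometry, and the reagent may attack the enolizable C4 ketone. Fallback: setting out from 18, condensation with N,N-dimethylformamide dimethyl acetal (toluene, rt, neutral) gives the aminomethylene dione F2. Oxalyl bromide (CH2Cl2, −40 °C) then converts the vinylogous amide carbonyl into the C10 bromide without liberating acid, forming 19, and aqueous hydrolysis comes back to the route at 20.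

3. Step 10 (tetronate formation). Under alkoxide the γ-hydroxy ynoate may undergo base-induced 1,3-prototropic (redox) isomerization to a γ-oxo enoate, or C9 may epimerize through the furanolate. Fallback: setting out from 14, neutral conjugate addition of pyrrolidine (THF, 0 °C) gives the β-pyrrolidinyl enoate F3. Hydrolysis with aqueous oxalic acid/THF gives the γ-hydroxy β-keto ester F4, which lactonizes to the tetronic acid F5 that still carries the free tertiary hydroxyl. Ac2O/DMAP/Et3N acetylates both the tertiary hydroxyl and the enol to give the enol acetate F6, and selective methanolysis of the enol acetate (MeOH, cat. imidazole, 0 °C) comes back to the route at 18.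

**Further compounds**

F1 | step 18 | [(4R,6R,10Z,11aR)-6-acetoxy-4-hydroxy-6,10-dimethyl-2,7-dioxo-2,4,5,6,7,8,9,11a-octahydrocyclodeca[b]furan-3-yl]methyl acetate (C4 epimer of 25) | O[C@@H]1C[C@@](C)(OC(C)=O)C(=O)CC/C(C)=C\[C@H]2OC(=O)C(COC(C)=O)=C12
F2 | step 13 | (3R,7Z)-1-[(tert-butyldiphenylsilyl)oxy]-8-[(2R,4Z)-4-[(dimethylamino)methylidene]-3,5-dioxotetrahydrofuran-2-yl]-3,7-dimethyl-4-oxooct-7-en-3-yl acetate | C[C@@](OC(C)=O)(CCO[Si](c1ccccc1)(c1ccccc1)C(C)(C)C)C(=O)CC/C(C)=C\[C@H]1OC(=O)/C(=C\N(C)C)C1=O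
F3 | step 10 | methyl (2E,4R,5Z,10R)-12-[(tert-butyldiphenylsilyl)oxy]-4,10-dihydroxy-6,10-dimethyl-9-oxo-3-(pyrrolidin-1-yl)dodeca-2,5-dienoate | C[C@@](O)(CCO[Si](c1ccccc1)(c1ccccc1)C(C)(C)C)C(=O)CC/C(C)=C\[C@@H](O)/C(N1CCCC1)=C\C(=O)OC
F4 | step 10 | methyl (4R,5Z,10R)-12-[(tert-butyldiphenylsilyl)oxy]-4,10-dihydroxy-6,10-dimethyl-3,9-dioxododec-5-enoate | C[C@@](O)(CCO[Si](c1ccccc1)(c1ccccc1)C(C)(C)C)C(=O)CC/C(C)=C\[C@@H](O)C(=O)CC(=O)OC
F5 | step 10 | (5R)-5-[(1Z,6R)-8-[(tert-butyldiphenylsilyl)oxy]-6-hydroxy-2,6-dimethyl-5-oxooct-1-en-1-yl]-4-hydroxyfuran-2(5H)-one | C[C@@](O)(CCO[Si](c1ccccc1)(c1ccccc1)C(C)(C)C)C(=O)CC/C(C)=C\[C@H]1OC(=O)C=C1O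
F6 | step 10 | (3R,7Z)-8-[(2R)-3-acetoxy-5-oxo-2,5-dihydrofuran-2-yl]-1-[(tert-butyldiphenylsilyl)oxy]-3,7-dimethyl-4-oxooct-7-en-3-yl acetate | C[C@@](OC(C)=O)(CCO[Si](c1ccccc1)(c1ccccc1)C(C)(C)C)C(=O)CC/C(C)=C\[C@H]1OC(=O)C=C1OC(C)=O
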